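Grey held half the catalyst G of green, yet by 19 min its Z had fallen 0.868 as far as green's on a log scale.

| flask | Z | G | L | time |
|---|---|---|---|---|
| green | 0.800 M | 0.0800 M |  |  |
| ochre | 0.800 M | 0.0800 M | 0.400 M |  |
| blue | 2.40 M | 0.0800 M |  |  |
| grey | 0.800 M | 0.0400 M |  |  |
| red | 0.400 M | 0.240 M |  | 19 min |

| run | time / min | [Z] / M |
|---|---|---|
| green run | 0.76 | 0.790 |
| green run | 1.2 | 0.756 |
| green run | 1.9 | 0.731 |
| green run | 3.0 | 0.698 |
| green run | 4.8 | 0.637 |
| green run | 7.6 | 0.575 |
| green run | 12 | 0.457 |
| green run | 19 | 0.326 |
| ochre run | 0.76 | 0.777 |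
| ochre run | 1.2 | 0.768 |
| ochre run | 1.9 | 0.735 |
| ochre run | 3.0 | 0.706 |
| ochre run | 4.8 | 0.652 |
| ochre run | 7.6 | 0.566 |
| ochre run | 12 | 0.462 |
| ochre run | 19 | 0.329 |
| blue run | 0.76 | 2.338 |
| blue run | 1.2 | 2.292 |
| blue run | 1.9 | 2.225 |
| blue run | 3.0 | 2.144 |
| blue run | 4.8 | 1.990 |
| blue run | 7.6 | 1.792 |
| blue run | 12 | 1.487 |
| blue run | 19 | 1.128 |
| grey run | 0.76 | 0.774 |
| grey run | 1.2 | 0.764 |
| grey run | 1.9 | 0.735 |
| grey run | 3.0 | 0.704 |
| grey run | 4.8 | 0.661 |
| grey run | 7.6 | 0.589 |
| grey run | 12 | 0.491 |
| grey run | 19 | 0.367 |

(readings scatter by 0.006 M)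

- apparent order in [Z] of the starting rate, round the charge of the green run (the rate where two percent of its Z have turned into L) (one fixed amount of L, the same in the runs compared)
- apparent order in [G] of the starting rate, round the charge of the green run (the rate where two percent of its Z have turned into L)
- Z in the red run at 19 min, as a share of the Z charged

- Overall: Z -> L, with G as catalyst.
- Constant volume, constant temperature.
- The analysis sees a species whether free or bound.
- An order is taken over about fifteen percent of the charge, up and down.

I took the log fall of Z over a fixed time, divided by that time, as a flask's loss constant, its pseudo-first-order constant. Green's was 0.0472 /min. Dividing one flask's fall by another's at the same time makes time drop out. Ochre over green gave 0.990, so I read no effect of the added 0.400 M of L and set L aside.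

How much of green's loss ran through G? I assumed a part free of G plus a part in proportion to G. Halving G then leaves the grey-to-green ratio short of one by half that second part, so I multiplied the shortfall by 2 and got 0.264: the G share, the fraction of a flask's loss constant that scales with G. For a rate of that form, the order in G equals this share, so I took 0.264 as green's order in G, though it is a reading averaged over 19 min.

What did red's G do? Red holds 3.00 times green's G, which in my reckoning lifted green's constant to 0.0722 /min.

Did red's lower Z matter too? Blue over green gave 0.841 for 3.00 times the Z, an apparent order in Z of 0.842. Red's charge of 0.400 M against green's 0.800 M then raised the constant to 0.0805 /min, and I expected 21.7% of red's Z left at 19 min.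

The forecast gave 0.86 in Z, 0.19 in G and 21% left, saying “I take about 20%, with wide uncertainty”. My order in G stood higher than its figure.

The simulation gives 0.80 in Z, 0.27 in G and 22.7% of red's Z left.

    G + Z ⇌ GZ (1.740 /M/min, 0.3906 /min)
    GZ → L + G (0.1560 /min)
    Z → Gu (0.01644 /min)
    Z → L (0.01866 /min)

The forecast's order in G came out low by a factor of 1.44, while the order in green stands at 0.27 beside my G share of 0.264. Red's 22.7% means a mean loss constant of 0.0780 /min, beside the 0.0805 /min I had reckoned for red from the G share.

(The earlier runs and the new flask stem from a simulated flask with made-up constants; noise was put on by code.)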